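**Plan**
- Retrosynthesis: ring C is opened first at O11–C11a, leaving a 2'-hydroxyisoflav-3-ene. Ring B is then cut at O5–C6 and C11b–C11a in one stroke, giving 4-prenylresorcinol and a ring D 2-arylacrolein.
- Enabling feature: ring A is a resorcinol, so O5 and C11b (ortho to O5, para to the C3 hydroxyl) act as a C,O-dinucleophile, and C6–C6a–C11a sits at the acrolein oxidation level. Phenol–enal condensation gives the 1-oxatriene O5=C4a–C11b=C11a–C6a=C6, which closes ring B by oxa-6π electrocyclisation.
- Forward order: ring D is dressed first (pyran ring, O10a by aldehyde-to-phenol oxidation, C10 prenyl, acrolein at the bromide). Ring B forms on joining the halves, and ring C is closed last.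
- Helpers: a temporary boron bridge and two acetates on the ring D phenols; the acetates are removed before ring C closure.
- Stereochemistry: the C6a=C11a alkene left by the ring B closure is a vinylogous phenol of the C3 hydroxyl. A chiral phosphoric acid protonates C6a face-selectively, and the ring D hydroxyl closes on C11a, cis by the tether, to give (6aR,11aR).

Key step: step 11

Remark: 2-bromo-4,5-dihydroxybenzaldehyde 1 is taken as a catalogue compound.

**Step 1**
Reactants: 1 2-bromo-4,5-dihydroxybenzaldehyde
Product: 2 2-bromo-5-hydroxy-4-[(2-methylbut-3-yn-2-yl)oxy]benzaldehyde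
Conditions: 3-chloro-3-methylbut-1-yne (1.1 equiv), DBU (1.1 equiv), CuCl2 (1 mol %), MeCN, 0 °C
Reagents that add atoms: 3-chloro-3-methylbut-1-yne, CC(C)(Cl)C#C
Why: copper-catalysed propargylic etherification of a phenoxide, in which one equivalent of base should ionise only the hydroxyl para to the formyl group, as in the selective 4-O-alkylation of 3,4-dihydroxybenzaldehyde.

**Step 2**
Reactants: 2
Product: 4 4-bromo-6-[(2-methylbut-3-yn-2-yl)oxy]benzene-1,3-diol, via aryl formate 3 (not isolated)
Conditions: mCPBA (1.2 equiv), CH2Cl2, 0 °C to rt; then K2CO3 (0.2 equiv), MeOH, 0 °C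
Reagents that add atoms: mCPBA, OOC(=O)c1cccc(Cl)c1
Why: Baeyer–Villiger (Dakin-type) oxidation in which the electron-rich aryl group, para to the ether oxygen, should migrate in preference to hydrogen, the terminal alkyne being inert to the peracid and methanolysis freeing the phenol.

**Step 3**
Reactants: 4
Product: 5 5-bromo-2,2-dimethyl-2H-chromene-6,8-diol
Conditions: o-xylene, 140 °C, argon
Reagents that add atoms: none
Why: aryl propargyl ether Claisen rearrangement followed by 1,5-hydrogen shift and oxa-6π electrocyclisation, which can form the pyran ring in one direction only because the other ortho carbon of the ether oxygen carries a hydroxyl.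

**Step 4**
Reactants: 5
Product: 6 5-bromo-2,2-dimethyl-6-[(2-methylbut-3-en-2-yl)oxy]-2H-chromen-8-ol
Conditions: tert-butyl 2-methylbut-3-en-2-yl carbonate (1.05 equiv), Pd(PPh3)4 (2 mol %), THF, 0 °C
Reagents that add atoms: tert-butyl 2-methylbut-3-en-2-yl carbonate, C=CC(C)(C)OC(=O)OC(C)(C)C
Why: Tsuji–Trost O-allylation in which the phenoxide attacks the 1,1-dimethylallyl palladium complex at its tertiary terminus; the more acidic hydroxyl next to bromine should react first, and the 8-O isomer is harmless because its only free ortho position is the same C7.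

**Step 5**
Reactants: 6
Product: 7 5-bromo-2,2-dimethyl-7-(3-methylbut-2-en-1-yl)-2H-chromene-6,8-diyl diacetate
Conditions: Ac2O, NaOAc, 140 °C
Reagents that add atoms: acetic anhydride, CC(=O)OC(C)=O
Why: aromatic Claisen rearrangement of the 1,1-dimethylallyl ether to the only free ortho carbon (C7) should deliver the linear prenyl group, and acetylation in the same pot caps both phenols before they can add to the new alkene.

**Step 6**
Reactants: 7; 8 2-bromo-3,3-diethoxyprop-1-ene
Product: 11 5-(3,3-diethoxyprop-1-en-2-yl)-2,2-dimethyl-7-(3-methylbut-2-en-1-yl)-2H-chromene-6,8-diyl diacetate, via vinyllithium 9 (not isolated), via vinylzinc chloride 10 (not isolated)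
Conditions: 8, t-BuLi (2.0 equiv), Et2O, −78 °C; ZnCl2 (1.1 equiv), THF, −78 °C to rt; then 7, Pd(OAc)2 (3 mol %), 2-dicyclohexylphosphino-2',6'-dimethoxybiphenyl (6 mol %), THF, 50 °C
Reagents that add atoms: none
Why: Negishi coupling, in which the organozinc should leave the aryl acetates untouched and the bulky biarylphosphine is suited to an aryl bromide with two ortho substituents.

**Step 7**
Reactants: 11
Product: 12 2-[6,8-bis(acetyloxy)-2,2-dimethyl-7-(3-methylbut-2-en-1-yl)-2H-chromen-5-yl]prop-2-enal
Conditions: oxalic acid (5 % aq.), THF, 0 °C to rt; crude product used at once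
Reagents that add atoms: water, O
Why: hydrolysis of the allylic acetal through a conjugated oxocarbenium ion should be far faster than cleavage of the aryl acetates, and the labile 2-arylacrolein is not stored.

**Step 8**
Reactants: 13 4-bromobenzene-1,3-diol
Product: 14 1-bromo-2,4-bis(methoxymethoxy)benzene
Conditions: MOMCl (2.5 equiv), i-Pr2NEt (3 equiv), CH2Cl2, 0 °C to rt
Reagents that add atoms: chloromethyl methyl ether, COCCl
Why: standard O-alkylation that gives acetal protecting groups able to withstand the aryllithium of the next step.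

**Step 9**
Reactants: 14
Product: 16 2,4-bis(methoxymethoxy)-1-(3-methylbut-2-en-1-yl)benzene, via aryllithium 15 (not isolated)
Conditions: n-BuLi (1.05 equiv), THF, −78 °C; CuBr·SMe2 (10 mol %), 1-bromo-3-methylbut-2-ene (1.2 equiv), −78 °C to 0 °C
Reagents that add atoms: 1-bromo-3-methylbut-2-ene, CC(C)=CCBr
Why: bromine–lithium exchange fixes the site, and copper-catalysed allylation of the aryllithium at the primary carbon of prenyl bromide should give the linear prenyl arene.

**Step 10**
Reactants: 16
Product: 17 4-(3-methylbut-2-en-1-yl)benzene-1,3-diol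
Conditions: HCl (1.25 M in MeOH), rt
Reagents that add atoms: none
Why: acetal exchange with methanol should remove both methoxymethyl groups under conditions mild enough that the ortho-prenyl phenol does not close to a chroman.

**Step 11**
Reactants: 12; 17
Product: 20 5-[7-hydroxy-6-(3-methylbut-2-en-1-yl)-2H-chromen-3-yl]-2,2-dimethyl-7-(3-methylbut-2-en-1-yl)-2H-chromene-6,8-diyl diacetate, via benzodioxaborin 18 (not isolated), via ortho-quinone methide 19 (not isolated)
Conditions: PhB(OH)2 (1.2 equiv), EtCO2H (0.3 equiv), toluene, reflux, azeotropic removal of water; 12 added slowly to 17 (1.3 equiv)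
Reagents that add atoms: none
Why: The aryl boronate of 17 binds the aldehyde of 12 and delivers the carbonyl carbon to the ortho carbon through a six-membered transition state (bond C11b–C11a, benzodioxaborin 18); loss of the boron bridge on heating gives the ortho-quinone methide 19, a 1-oxatriene that closes ring B by thermal oxa-6π electrocyclisation (bond O5–C6). The closest known reaction is the phenylboronic acid-mediated synthesis of 2H-chromenes from phenols and α,β-unsaturated aldehydes, a formal 3+3 annulation. Ring B closes by a disrotatory six-electron electrocyclisation and no stereocentre is formed, since C6a and C11a end as the two alkene carbons. The step needs 1,2- and not 1,4-attack on the enal and attack at the resorcinol carbon that becomes C11b: the boron template brings only the carbonyl carbon within reach of an ortho carbon, the wanted carbon is para to the second hydroxyl and unhindered, the carbon between the two oxygens is crowded, and the remaining ortho carbon carries the prenyl group. The ring D phenols are acetylated, so they can neither act as the phenol partner nor close ring C early, and slow addition of 12 should hold back polymerisation and a second annulation on the product.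

**Step 12**
Reactants: 20
Product: 21 5-[7-hydroxy-6-(3-methylbut-2-en-1-yl)-2H-chromen-3-yl]-2,2-dimethyl-7-(3-methylbut-2-en-1-yl)-2H-chromene-6,8-diol
Conditions: N2H4·H2O (2.5 equiv), THF/MeOH, 0 °C, argon; crude product used at once
Reagents that add atoms: none
Why: hydrazinolysis should cleave the aryl acetates under near-neutral, non-oxidising conditions that leave the acid-sensitive isoflavene alkene and the electron-rich phenols intact.

**Step 13**
Reactants: 21
Product: 22 Lespecyrtin E3, the (6aR,11aR)-pterocarpan
Conditions: 3,3'-bis(2,4,6-triisopropylphenyl)-1,1'-binaphthyl-2,2'-diyl hydrogen phosphate (10 mol %, antipode that gives 22), toluene, 4 Å MS, −20 °C to 0 °C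
Reagents that add atoms: none
Why: Proposed new method: the C6a=C11a alkene of 21 is a vinylogous phenol of the ring A hydroxyl, so the chiral phosphoric acid, held by a hydrogen bond to the ortho hydroxyl of ring D, should protonate C6a on one face to give a para-quinone methide/phosphate ion pair in which that hydroxyl closes ring C by 5-exo attack on C11a, C6a being set by the catalyst and C11a by the tether, which allows only cis fusion; the closest known reaction types are chiral phosphoric acid-catalysed additions to quinone methides generated by protonation of hydroxystyrenes and chiral Brønsted acid-catalysed intramolecular hydroalkoxylation of styrenes, the prenyl and pyran alkenes lack the phenol push and should not be protonated, and the catalyst antipode that gives the 6aR,11aR series has to be fixed in a first trial.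

**Compound list**
1 | 2-bromo-4,5-dihydroxybenzaldehyde | O=Cc1cc(O)c(O)cc1Br | starting material
2 | 2-bromo-5-hydroxy-4-[(2-methylbut-3-yn-2-yl)oxy]benzaldehyde | O=Cc1cc(O)c(OC(C)(C)C#C)cc1Br | intermediate
3 | 2-bromo-5-hydroxy-4-[(2-methylbut-3-yn-2-yl)oxy]phenyl formate | O=COc1cc(O)c(OC(C)(C)C#C)cc1Br | intermediate
4 | 4-bromo-6-[(2-methylbut-3-yn-2-yl)oxy]benzene-1,3-diol | Oc1cc(O)c(OC(C)(C)C#C)cc1Br | intermediate
5 | 5-bromo-2,2-dimethyl-2H-chromene-6,8-diol | CC1(C)C=Cc2c(Br)c(O)cc(O)c2O1 | intermediate
6 | 5-bromo-2,2-dimethyl-6-[(2-methylbut-3-en-2-yl)oxy]-2H-chromen-8-ol | CC1(C)C=Cc2c(Br)c(OC(C)(C)C=C)cc(O)c2O1 | intermediate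
7 | 5-bromo-2,2-dimethyl-7-(3-methylbut-2-en-1-yl)-2H-chromene-6,8-diyl diacetate | CC(=O)Oc1c(Br)c2C=CC(C)(C)Oc2c(OC(C)=O)c1CC=C(C)C | intermediate
8 | 2-bromo-3,3-diethoxyprop-1-ene | C=C(Br)C(OCC)OCC | starting material
9 | [1-(diethoxymethyl)ethenyl]lithium | [Li]C(=C)C(OCC)OCC | intermediate
10 | chlorido[1-(diethoxymethyl)ethenyl]zinc | Cl[Zn]C(=C)C(OCC)OCC | intermediate
11 | 5-(3,3-diethoxyprop-1-en-2-yl)-2,2-dimethyl-7-(3-methylbut-2-en-1-yl)-2H-chromene-6,8-diyl diacetate | CCOC(OCC)C(=C)c1c(OC(C)=O)c(CC=C(C)C)c(OC(C)=O)c2OC(C)(C)C=Cc12 | intermediate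
12 | 2-[6,8-bis(acetyloxy)-2,2-dimethyl-7-(3-methylbut-2-en-1-yl)-2H-chromen-5-yl]prop-2-enal | O=CC(=C)c1c(OC(C)=O)c(CC=C(C)C)c(OC(C)=O)c2OC(C)(C)C=Cc12 | intermediate
13 | 4-bromobenzene-1,3-diol | Oc1ccc(Br)c(O)c1 | starting material
14 | 1-bromo-2,4-bis(methoxymethoxy)benzene | COCOc1ccc(Br)c(OCOC)c1 | intermediate
15 | [2,4-bis(methoxymethoxy)phenyl]lithium | [Li]c1ccc(OCOC)cc1OCOC | intermediate
16 | 2,4-bis(methoxymethoxy)-1-(3-methylbut-2-en-1-yl)benzene | COCOc1ccc(CC=C(C)C)c(OCOC)c1 | intermediate
17 | 4-(3-methylbut-2-en-1-yl)benzene-1,3-diol | CC(C)=CCc1ccc(O)cc1O | intermediate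
18 | 5-{1-[7-hydroxy-6-(3-methylbut-2-en-1-yl)-2-phenyl-4H-1,3,2-benzodioxaborinin-4-yl]ethenyl}-2,2-dimethyl-7-(3-methylbut-2-en-1-yl)-2H-chromene-6,8-diyl diacetate, racemic at C4 of the boron ring | CC(C)=CCc1cc2C(OB(c3ccccc3)Oc2cc1O)C(=C)c1c(OC(C)=O)c(CC=C(C)C)c(OC(C)=O)c2OC(C)(C)C=Cc12 | intermediate
19 | 5-{3-[4-hydroxy-5-(3-methylbut-2-en-1-yl)-6-oxocyclohexa-2,4-dien-1-ylidene]prop-1-en-2-yl}-2,2-dimethyl-7-(3-methylbut-2-en-1-yl)-2H-chromene-6,8-diyl diacetate, drawn as the ortho-quinone methide of ring A | CC(C)=CCC1=CC(=CC(=C)c2c(OC(C)=O)c(CC=C(C)C)c(OC(C)=O)c3OC(C)(C)C=Cc23)C(=O)C=C1O | intermediate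
20 | 5-[7-hydroxy-6-(3-methylbut-2-en-1-yl)-2H-chromen-3-yl]-2,2-dimethyl-7-(3-methylbut-2-en-1-yl)-2H-chromene-6,8-diyl diacetate | CC(C)=CCc1cc2C=C(COc2cc1O)c1c(OC(C)=O)c(CC=C(C)C)c(OC(C)=O)c2OC(C)(C)C=Cc12 | intermediate
21 | 5-[7-hydroxy-6-(3-methylbut-2-en-1-yl)-2H-chromen-3-yl]-2,2-dimethyl-7-(3-methylbut-2-en-1-yl)-2H-chromene-6,8-diol | CC(C)=CCc1cc2C=C(COc2cc1O)c1c(O)c(CC=C(C)C)c(O)c2OC(C)(C)C=Cc12 | intermediate
22 | Lespecyrtin E3, (6aR,11aR)-cis-pterocarpan with C2 and C10 prenyl groups, C3 and C9 hydroxyls and a 2,2-dimethylpyran ring fused at C7–C8 | CC(C)=CCc1cc2c(cc1O)OC[C@H]1c3c4c(c(O)c(CC=C(C)C)c3O[C@@H]21)OC(C)(C)C=C4 | target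

**Totals**
Total step count: 13. Longest linear sequence: 10 steps (steps 1 to 7, then 11 to 13).

**Steps most likely to fail**

Step 13. The face selectivity of the protonation may be low, the acid may be too weak to protonate C6a, or the product may lose enantiopurity by acid-induced reopening of ring C. Fallback: from 21, an achiral acid (diphenyl phosphate, 5 mol %, toluene, rt) should give the racemic cis-fused pterocarpan F1 by the same protonation and ring closure without face control. Preparative HPLC on a cellulose tris(3,5-dimethylphenylcarbamate) phase then separates the enantiomers, and the (6aR,11aR) fraction is 22.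

Step 11. Conjugate addition to the acrolein or its polymerisation may outrun the templated 1,2-addition. The carbon between the two ring A oxygens may also compete, and a second annulation on the product is possible. Fallback: from 12 and 17, base-catalysed oxa-Michael addition (1,4-diazabicyclo[2.2.2]octane, 10 mol %, MeCN, 0 °C) of the less hindered hydroxyl of 17 should give the 3-aryloxy-2-arylpropanal F2. Pyridinium p-toluenesulfonate (toluene, 60 °C, 4 Å MS) then closes ring B by intramolecular hydroxyalkylation of the ring A carbon para to the free hydroxyl and loss of water, which returns to the route at 20. The order of bond formation is reversed (O5–C6 first, C11b–C11a second) and no boron template is used.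

Step 6. Oxidative addition and transmetalation may be slow at the doubly ortho-substituted bromide, and the α-branched vinylmetal may be lost by protonation. Fallback: from 7, Suzuki–Miyaura coupling with the unbranched (E)-2-(2-ethoxyvinyl)-4,4,5,5-tetramethyl-1,3,2-dioxaborolane (Pd(OAc)2, 2-dicyclohexylphosphino-2',6'-dimethoxybiphenyl, K3PO4, toluene, 80 °C) should give the enol ether F3. Mild acid (oxalic acid, aq. THF) gives the arylacetaldehyde F4, and α-methylenation with N,N-dimethylmethyleneiminium iodide and Et3N (CH2Cl2, rt) returns to the route at 12, bypassing 11.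

**Further compounds**
F1 | step 13 | racemic cis-pterocarpan, 1:1 mixture of 22 and its enantiomer | CC(C)=CCc1cc2c(cc1O)OC[C@H]1c3c4c(c(O)c(CC=C(C)C)c3O[C@@H]21)OC(C)(C)C=C4.CC(C)=CCc1cc2c(cc1O)OC[C@@H]1c3c4c(c(O)c(CC=C(C)C)c3O[C@H]21)OC(C)(C)C=C4
F2 | step 11 | 5-{1-[3-hydroxy-4-(3-methylbut-2-en-1-yl)phenoxy]-3-oxopropan-2-yl}-2,2-dimethyl-7-(3-methylbut-2-en-1-yl)-2H-chromene-6,8-diyl diacetate, racemic | O=CC(COc1ccc(CC=C(C)C)c(O)c1)c1c(OC(C)=O)c(CC=C(C)C)c(OC(C)=O)c2OC(C)(C)C=Cc12
F3 | step 6 | 5-[(E)-2-ethoxyethenyl]-2,2-dimethyl-7-(3-methylbut-2-en-1-yl)-2H-chromene-6,8-diyl diacetate | CCO/C=C/c1c(OC(C)=O)c(CC=C(C)C)c(OC(C)=O)c2OC(C)(C)C=Cc12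
F4 | step 6 | 2,2-dimethyl-7-(3-methylbut-2-en-1-yl)-5-(2-oxoethyl)-2H-chromene-6,8-diyl diacetate | O=CCc1c(OC(C)=O)c(CC=C(C)C)c(OC(C)=O)c2OC(C)(C)C=Cc12
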